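## Retrosynthetic overview

1. The target acid comes from its methyl ester; the C3–CH2CO2Me bond is made by adding a silyl ketene acetal to the peroxycarbenium ion of a 3-hydroxy-1,2-dioxolane.
2. The 1,2-dioxolane, the only ring of the target and the last ring formed, comes from asymmetric conjugate hydroperoxidation and hemiketalization of an (E)-β,β-disubstituted enone (sets C5).
3. The enone comes from a terminal alkyne by methylalumination and acylation; the alkyne comes from a stereoinvertive copper-catalysed sp3–sp3 coupling of a secondary tosylate with 8-phenyloctylmagnesium bromide.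
4. The tosylate comes from cis-4,6-dimethyl-δ-valerolactone, made by one-pot dearomatizing asymmetric hydrogenation of 4,6-dimethyl-2-pyranone (key step). This lactone is the first ring and is opened in the next step; cis-lactone plus inversion at the carbinol carbon gives the anti-1,3-dimethyl unit.

Assumption: the sense of induction of the chiral catalysts in steps 1 and 6 is taken as written; if either proves opposite, the enantiomeric ligand (step 1) or the pseudoenantiomeric quinine-derived amine (step 6) is used.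

## Route

Step 1
Reactants: 1 4,6-dimethyl-2H-pyran-2-one
Product: 3 (4S,6R)-4,6-dimethyloxan-2-one (cis-lactone), via dihydropyranone 2 (not isolated)
Conditions: H2 (60 bar), Ru(OAc)2(L) (0.5 mol%; L = (S)-(6,6'-dimethoxybiphenyl-2,2'-diyl)bis[bis(3,5-di-tert-butylphenyl)phosphane]), HBF4·OEt2 (1 mol%), i-PrOH/CH2Cl2, 60 °C; then 5% Pd/C, H2 (5 bar), 25 °C, same pot
Reagents that add atoms: none
Why: Dearomatizing asymmetric hydrogenation: cationic Ru–biaryl diphosphane catalysts reduce the C5=C6 enol-ester bond of 2-pyranones with high enantioselectivity (sets C6 as R), and the remaining C3=C4 bond is then hydrogenated on Pd/C from the face anti to the C6 methyl group, giving the cis (4S) lactone.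

Step 2
Reactants: 3 (4S,6R)-4,6-dimethyloxan-2-one
Product: 5 (2R,4R)-4-methylhept-6-yn-2-ol, via lactol 4 (not isolated)
Conditions: i-Bu2AlH (1.1 equiv), CH2Cl2, −78 °C; then MeOH, K2CO3 (2 equiv), dimethyl (1-diazo-2-oxopropyl)phosphonate (1.3 equiv), −78 °C → rt
Reagents that add atoms: dimethyl (1-diazo-2-oxopropyl)phosphonate, COP(=O)(OC)C(=[N+]=[N-])C(C)=O
Why: Low-temperature i-Bu2AlH reduction stops at the lactol, whose open hydroxy-aldehyde form undergoes Seyferth–Gilbert homologation with the Ohira–Bestmann reagent; neither stereocenter is touched (the aldehyde α-carbon is a CH2; the C4 descriptor changes from S to R only because the priorities change).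

Step 3
Reactants: 5 (2R,4R)-4-methylhept-6-yn-2-ol
Product: 6 (2R,4R)-4-methylhept-6-yn-2-yl 4-methylbenzenesulfonate
Conditions: TsCl (1.3 equiv), pyridine, DMAP (cat.), CH2Cl2, 0 °C → rt
Reagents that add atoms: 4-methylbenzenesulfonyl chloride, Cc1ccc(cc1)S(Cl)(=O)=O
Why: O-sulfonylation of the secondary alcohol occurs with retention at carbon and activates it for substitution.

Step 4
Reactants: 6 (2R,4R)-4-methylhept-6-yn-2-yl 4-methylbenzenesulfonate; 7 (8-bromooctyl)benzene
Product: 9 [(9R,11S)-9,11-dimethyltetradec-13-yn-1-yl]benzene, via Grignard reagent 8 (not isolated)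
Conditions: 7, Mg, THF, 40 °C (gives 8, 3 equiv); then 6, CuI (10 mol%), TMEDA (20 mol%), LiOMe (1 equiv), THF, 0 °C, 24 h
Reagents that add atoms: none
Why: Copper-catalysed SN2-type cross-coupling of a secondary alkyl tosylate with a primary alkyl Grignard reagent proceeds with clean inversion, which turns the carbinol carbon into the 9R methyl-bearing center (anti to the 11-methyl); one equivalent of 8 is consumed by the alkyne C–H, which is restored on work-up.

Step 5
Reactants: 9 [(9R,11S)-9,11-dimethyltetradec-13-yn-1-yl]benzene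
Product: 11 (3E,6S,8R)-4,6,8-trimethyl-16-phenylhexadec-3-en-2-one, via alkenylalane 10 (not isolated)
Conditions: AlMe3 (2.5 equiv), Cp2ZrCl2 (0.25 equiv), ClCH2CH2Cl, 0 °C → rt; volatiles removed; then AcCl (1.5 equiv), Pd(PPh3)4 (5 mol%), THF, 0 °C → rt
Reagents that add atoms: trimethylaluminium, C[Al](C)C; acetyl chloride, CC(Cl)=O
Why: Zirconium-catalysed methylalumination (Negishi carboalumination) adds CH3 and Al syn with CH3 on the internal carbon, and palladium-catalysed acylation of the alkenylalane proceeds with retention, so only the E enone forms; no stereocenter is touched.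

Step 6
Reactants: 11 (3E,6S,8R)-4,6,8-trimethyl-16-phenylhexadec-3-en-2-one
Product: 12 (3RS,5S)-5-[(2S,4R)-2,4-dimethyl-12-phenyldodecyl]-3,5-dimethyl-1,2-dioxolan-3-ol
Conditions: H2O2 (50% aq, 3 equiv), 9-amino-9-deoxy-epi-quinidine (10 mol%), CCl3CO2H (20 mol%), 1,4-dioxane, 32 °C, 48 h
Reagents that add atoms: hydrogen peroxide, OO
Why: Proposed new method: the primary amine salt forms the (E)-iminium ion of the enone, H2O2 adds to one face of the β-carbon under direction of the protonated quinuclidine, and the β-hydroperoxy ketone closes to the peroxyhemiketal, which sets C5 (S) under catalyst control and makes the dioxolane ring; the closest known reaction type is the cinchona primary amine-catalysed asymmetric hydroperoxidation of β-monosubstituted acyclic enones with H2O2, and the untested element is the β,β-disubstituted acyclic substrate.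

Step 7
Reactants: 12 (3RS,5S)-5-[(2S,4R)-2,4-dimethyl-12-phenyldodecyl]-3,5-dimethyl-1,2-dioxolan-3-ol
Product: 14 methyl 2-[(3R,5S)-5-[(2S,4R)-2,4-dimethyl-12-phenyldodecyl]-3,5-dimethyl-1,2-dioxolan-3-yl]acetate, via dioxolanyl acetate 13 (not isolated)
Conditions: Ac2O, pyridine, DMAP (cat.), CH2Cl2, 0 °C; concentrate; then CH2=C(OMe)OSiMe2t-Bu (3 equiv), Me3SiOTf (0.3 equiv), CH2Cl2, −78 → −40 °C; silica gel separation of the C3 epimers
Reagents that add atoms: tert-butyl[(1-methoxyethenyl)oxy]dimethylsilane, C=C(OC)O[Si](C)(C)C(C)(C)C (acetic anhydride, CC(=O)OC(C)=O, supplies only the acetyl group of 13)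
Why: Ionization of the acetate gives a peroxycarbenium ion that is trapped by the silyl ketene acetal (Mukaiyama-type SN1 substitution known for 3-acyloxy-1,2-dioxolanes); C5 is untouched, C3 forms with only a weak bias (attack anti to the larger C5 substituent favors the wanted 3R isomer, about 1–2:1 expected), and the 3R,5S ester is isolated by chromatography from its C3 epimer.

Step 8
Reactants: 14 methyl 2-[(3R,5S)-5-[(2S,4R)-2,4-dimethyl-12-phenyldodecyl]-3,5-dimethyl-1,2-dioxolan-3-yl]acetate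
Product: 15 2-[(3R,5S)-5-[(2S,4R)-2,4-dimethyl-12-phenyldodecyl]-3,5-dimethyl-1,2-dioxolan-3-yl]acetic acid
Conditions: LiOH·H2O (3 equiv), THF/H2O 3:1, 0 °C → rt; then 1 M HCl to pH 3
Reagents that add atoms: lithium hydroxide, [Li+].[OH-]
Why: Ester saponification (BAc2) leaves the di-tert-alkyl peroxide intact, as in known syntheses of 1,2-dioxolane-3-acetic acids, and affects no stereocenter.

## Compound list

1 | 4,6-dimethyl-2H-pyran-2-one | CC1=CC(C)=CC(=O)O1 | starting material
2 | (6R)-4,6-dimethyl-5,6-dihydro-2H-pyran-2-one | C[C@@H]1CC(C)=CC(=O)O1 | intermediate (not isolated)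
3 | (4S,6R)-4,6-dimethyloxan-2-one | C[C@@H]1C[C@H](C)CC(=O)O1 | intermediate
4 | (4S,6R)-4,6-dimethyloxan-2-ol (anomer mixture) | C[C@@H]1C[C@H](C)CC(O)O1 | intermediate (not isolated)
5 | (2R,4R)-4-methylhept-6-yn-2-ol | C[C@@H](O)C[C@H](C)CC#C | intermediate
6 | (2R,4R)-4-methylhept-6-yn-2-yl 4-methylbenzenesulfonate | C[C@@H](OS(=O)(=O)c1ccc(C)cc1)C[C@H](C)CC#C | intermediate
7 | (8-bromooctyl)benzene | BrCCCCCCCCc1ccccc1 | starting material
8 | bromo(8-phenyloctyl)magnesium | Br[Mg]CCCCCCCCc1ccccc1 | intermediate (not isolated)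
9 | [(9R,11S)-9,11-dimethyltetradec-13-yn-1-yl]benzene | C[C@H](CCCCCCCCc1ccccc1)C[C@H](C)CC#C | intermediate
10 | dimethyl[(1E,4S,6R)-2,4,6-trimethyl-14-phenyltetradec-1-en-1-yl]alumane | C[C@H](CCCCCCCCc1ccccc1)C[C@H](C)C/C(C)=C/[Al](C)C | intermediate (not isolated)
11 | (3E,6S,8R)-4,6,8-trimethyl-16-phenylhexadec-3-en-2-one | C[C@H](CCCCCCCCc1ccccc1)C[C@H](C)C/C(C)=C/C(C)=O | intermediate
12 | (3RS,5S)-5-[(2S,4R)-2,4-dimethyl-12-phenyldodecyl]-3,5-dimethyl-1,2-dioxolan-3-ol | C[C@H](CCCCCCCCc1ccccc1)C[C@H](C)C[C@@]1(C)CC(C)(O)OO1 | intermediate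
13 | (3RS,5S)-5-[(2S,4R)-2,4-dimethyl-12-phenyldodecyl]-3,5-dimethyl-1,2-dioxolan-3-yl acetate | C[C@H](CCCCCCCCc1ccccc1)C[C@H](C)C[C@@]1(C)CC(C)(OC(C)=O)OO1 | intermediate (not isolated)
14 | methyl 2-[(3R,5S)-5-[(2S,4R)-2,4-dimethyl-12-phenyldodecyl]-3,5-dimethyl-1,2-dioxolan-3-yl]acetate | C[C@H](CCCCCCCCc1ccccc1)C[C@H](C)C[C@@]1(C)C[C@](C)(CC(=O)OC)OO1 | intermediate
15 | 2-[(3R,5S)-5-[(2S,4R)-2,4-dimethyl-12-phenyldodecyl]-3,5-dimethyl-1,2-dioxolan-3-yl]acetic acid | C[C@H](CCCCCCCCc1ccccc1)C[C@H](C)C[C@@]1(C)C[C@](C)(CC(=O)O)OO1 | target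

## Step count and risks

Total step count: 8. Longest linear sequence: 8 steps from 1 (7 is purchased).

**Step 6 (asymmetric hydroperoxidation).** The quaternary β-carbon slows the addition, and E/Z scrambling of the iminium ion through a dienamine would erode the C5 configuration. The fallback sets out from 11 and returns at 12, and replaces catalytic peroxidation by a stereospecific oxetane opening:
- Luche reduction (NaBH4, CeCl3, MeOH) gives (2RS,3E,6S,8R)-4,6,8-trimethyl-16-phenylhexadec-3-en-2-ol F3.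
- Shi epoxidation (fructose-derived ketone catalyst, KHSO5, K2CO3, MeCN/H2O, 0 °C; the ketone enantiomer that gives the 2R,3R oxirane) gives (1RS)-1-[(2R,3R)-3-[(2S,4R)-2,4-dimethyl-12-phenyldodecyl]-3-methyloxiran-2-yl]ethan-1-ol F4.
- Hydride opening at the secondary epoxide carbon with NaAlH2(OCH2CH2OMe)2 (THF, 0 °C) gives (2RS,4R,6S,8R)-4,6,8-trimethyl-16-phenylhexadecane-2,4-diol F5.
- Selective mesylation of the secondary hydroxyl (MsCl, Et3N, −20 °C) gives (2RS,4R,6S,8R)-4-hydroxy-4,6,8-trimethyl-16-phenylhexadecan-2-yl methanesulfonate F6, and KOt-Bu (THF) closes it to (2R,4RS)-2-[(2S,4R)-2,4-dimethyl-12-phenyldodecyl]-2,4-dimethyloxetane F7.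
- Anhydrous H2O2 in Et2O with catalytic Me3SiOTf (−78 → 0 °C) opens the oxetane at the tertiary carbon with inversion to (2RS,4S,6S,8R)-4-hydroperoxy-4,6,8-trimethyl-16-phenylhexadecan-2-ol F8.
- 2-Methoxypropene with pyridinium tosylate gives (2RS,4S,6S,8R)-4-[(2-methoxypropan-2-yl)peroxy]-4,6,8-trimethyl-16-phenylhexadecan-2-ol F9, and Dess–Martin oxidation gives (4S,6S,8R)-4-[(2-methoxypropan-2-yl)peroxy]-4,6,8-trimethyl-16-phenylhexadecan-2-one F10.
- Aqueous AcOH in THF removes the peroxyketal, and the hydroperoxy ketone closes to 12.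

**Step 7 (C3 formation).** The peroxycarbenium ion sees only methyl versus CH2R at C5, so the C3 epimers may form close to 1:1 and must be separated. The fallback sets out from 13 and returns at 15, and replaces substrate control by auxiliary control. The chlorotitanium enolate of 1-[(4S)-4-(propan-2-yl)-2-sulfanylidene-1,3-thiazolidin-3-yl]ethan-1-one (TiCl4, i-Pr2NEt, CH2Cl2, −78 °C) is added to 13, which TiCl4 ionizes. The shielded enolate face then decides the C3 configuration and gives 2-[(3R,5S)-5-[(2S,4R)-2,4-dimethyl-12-phenyldodecyl]-3,5-dimethyl-1,2-dioxolan-3-yl]-1-[(4S)-4-(propan-2-yl)-2-sulfanylidene-1,3-thiazolidin-3-yl]ethan-1-one F11 (the 4R auxiliary is used if the sense is opposite). LiOH (THF/H2O, 0 °C) cleaves the auxiliary and gives 15 directly.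

**Step 4 (secondary tosylate coupling).** Elimination, and loss of copper as an unreactive acetylide of the terminal alkyne, can lower the yield. The fallback sets out from 6 (and 7) and returns at 9, and replaces the organometallic coupling by a stabilized-carbanion SN2 with the same inversion. Bromide 7 and PhSO2Na (DMF, 80 °C) give [(8-phenyloctyl)sulfonyl]benzene F1. Its lithio derivative (n-BuLi, THF/DMPU, −78 °C → rt, 2.2 equiv to cover the alkyne C–H) displaces the tosylate of 6 to give {[(8RS,9S,11S)-9,11-dimethyl-1-phenyltetradec-13-yn-8-yl]sulfonyl}benzene F2. Reductive desulfonylation (sodium amalgam, Na2HPO4, MeOH, −20 °C) gives 9.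

## Further compounds

F1 | step 4 | [(8-phenyloctyl)sulfonyl]benzene | O=S(=O)(CCCCCCCCc1ccccc1)c1ccccc1
F2 | step 4 | {[(8RS,9S,11S)-9,11-dimethyl-1-phenyltetradec-13-yn-8-yl]sulfonyl}benzene | C[C@H](C(CCCCCCCc1ccccc1)S(=O)(=O)c1ccccc1)C[C@H](C)CC#C
F3 | step 6 | (2RS,3E,6S,8R)-4,6,8-trimethyl-16-phenylhexadec-3-en-2-ol | C[C@H](CCCCCCCCc1ccccc1)C[C@H](C)C/C(C)=C/C(C)O
F4 | step 6 | (1RS)-1-[(2R,3R)-3-[(2S,4R)-2,4-dimethyl-12-phenyldodecyl]-3-methyloxiran-2-yl]ethan-1-ol | C[C@H](CCCCCCCCc1ccccc1)C[C@H](C)C[C@@]1(C)O[C@@H]1C(C)O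
F5 | step 6 | (2RS,4R,6S,8R)-4,6,8-trimethyl-16-phenylhexadecane-2,4-diol | C[C@H](CCCCCCCCc1ccccc1)C[C@H](C)C[C@@](C)(O)CC(C)O
F6 | step 6 | (2RS,4R,6S,8R)-4-hydroxy-4,6,8-trimethyl-16-phenylhexadecan-2-yl methanesulfonate | C[C@H](CCCCCCCCc1ccccc1)C[C@H](C)C[C@@](C)(O)CC(C)OS(C)(=O)=O
F7 | step 6 | (2R,4RS)-2-[(2S,4R)-2,4-dimethyl-12-phenyldodecyl]-2,4-dimethyloxetane | C[C@H](CCCCCCCCc1ccccc1)C[C@H](C)C[C@]1(C)CC(C)O1
F8 | step 6 | (2RS,4S,6S,8R)-4-hydroperoxy-4,6,8-trimethyl-16-phenylhexadecan-2-ol | C[C@H](CCCCCCCCc1ccccc1)C[C@H](C)C[C@](C)(OO)CC(C)O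
F9 | step 6 | (2RS,4S,6S,8R)-4-[(2-methoxypropan-2-yl)peroxy]-4,6,8-trimethyl-16-phenylhexadecan-2-ol | C[C@H](CCCCCCCCc1ccccc1)C[C@H](C)C[C@](C)(OOC(C)(C)OC)CC(C)O
F10 | step 6 | (4S,6S,8R)-4-[(2-methoxypropan-2-yl)peroxy]-4,6,8-trimethyl-16-phenylhexadecan-2-one | C[C@H](CCCCCCCCc1ccccc1)C[C@H](C)C[C@](C)(OOC(C)(C)OC)CC(C)=O
F11 | step 7 | 2-[(3R,5S)-5-[(2S,4R)-2,4-dimethyl-12-phenyldodecyl]-3,5-dimethyl-1,2-dioxolan-3-yl]-1-[(4S)-4-(propan-2-yl)-2-sulfanylidene-1,3-thiazolidin-3-yl]ethan-1-one | C[C@H](CCCCCCCCc1ccccc1)C[C@H](C)C[C@@]1(C)C[C@](C)(CC(=O)N2[C@@H](C(C)C)CSC2=S)OO1
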